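**Plan**

Cuts: first the four O-benzyl groups. Next C2–C1' of unit 1 (benzo ring A, pyranone ring C, aryl ring B), giving a chromone and an arylboronic acid. Then O1–C8a and C4–C4a of unit 2 (benzo ring D, pyranone ring F, aryl ring E) in one operation, giving an aryne and a chiral β-silyloxy ester. Last the ring B–O–ring E ether bond at ring E.
Enabling feature: in unit 2, O1 and the carbonyl carbon C4 sit on the adjacent ring D carbons C8a and C4a, and C4a lies next to the oxygenated C5. This is the pattern left when a nucleophile and an electrophile add across a 3-alkoxyaryne.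
Forward order: diaryl ether B–O–E, three-carbon chain on ring E, ring F closed onto ring D, boron on ring B, union with the preformed rings A/C, debenzylation.
Stereochemistry: C2 of unit 2 comes from Noyori hydrogenation of a β-keto ester with RuCl2[(R)-BINAP] and passes untouched through the annulation. C2 of unit 1 comes from catalyst control by (R)-t-BuPyOx in the conjugate addition.

Key step: step 10

Assumption: the sense of induction of t-BuPyOx on the chromone is taken by analogy with 3-substituted cyclohexenones, where the (S)-ligand gives the R product and the same face would give a (2R)-flavanone. The (R)-ligand is therefore specified, and its commercial antipode would be used if the sense proved reversed.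

**Step 1**
Reactants: 1 5-bromosalicylaldehyde
Product: 2 2-(benzyloxy)-5-bromobenzaldehyde
Conditions: BnBr, K2CO3, DMF, rt
Reagents that add atoms: benzyl bromide, BrCc1ccccc1
Why: Williamson etherification of the acidic salicylaldehyde phenol with a primary benzylic bromide should be clean, and it fixes the bromine para to the protected oxygen as ring B requires.

**Step 2**
Reactants: 2 2-(benzyloxy)-5-bromobenzaldehyde
Product: 4 2-(benzyloxy)-5-bromophenol, via aryl formate 3 (not isolated)
Conditions: mCPBA, CH2Cl2, 0 °C to rt; aq NaHCO3 wash, concentrate; K2CO3 (cat.), MeOH, rt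
Reagents that add atoms: meta-chloroperbenzoic acid, O=C(OO)c1cccc(Cl)c1
Why: Baeyer–Villiger oxidation in which the electron-rich ortho-alkoxyaryl group migrates in preference to hydride (the peracid counterpart of the Dakin oxidation, which itself would need a free phenol) should give formate 3, whose mild methanolysis frees the phenol meta to bromine.

**Step 3**
Reactants: 4 2-(benzyloxy)-5-bromophenol; 5 4'-fluoroacetophenone
Product: 6 1-{4-[2-(benzyloxy)-5-bromophenoxy]phenyl}ethanone
Conditions: K2CO3, DMF, 120 °C
Reagents that add atoms: none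
Why: Nucleophilic aromatic substitution (addition–elimination through a Meisenheimer adduct) is activated by the para acetyl group and by fluoride as leaving group, whereas the unactivated aryl bromide should stay inert.

**Step 4**
Reactants: 6 1-{4-[2-(benzyloxy)-5-bromophenoxy]phenyl}ethanone
Product: 7 methyl 3-{4-[2-(benzyloxy)-5-bromophenoxy]phenyl}-3-oxopropanoate
Conditions: NaH, (MeO)2CO, THF, reflux; then aq HCl
Reagents that add atoms: dimethyl carbonate, COC(=O)OC
Why: Crossed Claisen condensation of the methyl ketone enolate with non-enolisable dimethyl carbonate is driven to completion by deprotonation of the β-keto ester formed.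

**Step 5**
Reactants: 7 methyl 3-{4-[2-(benzyloxy)-5-bromophenoxy]phenyl}-3-oxopropanoate
Product: 8 methyl (S)-3-{4-[2-(benzyloxy)-5-bromophenoxy]phenyl}-3-hydroxypropanoate
Conditions: H2 (50 bar), RuCl2[(R)-BINAP] (0.5 mol %), MeOH, 50 °C
Reagents that add atoms: none
Why: Noyori asymmetric hydrogenation of a β-keto ester, in which the ester carbonyl chelates ruthenium and (R)-BINAP directs hydride to the same face that turns acetoacetate into the (R)-hydroxybutanoate, should set the carbinol centre, here named S because aryl outranks CH2CO2Me, while aryl bromide and benzyl ether are inert to the homogeneous catalyst.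

**Step 6**
Reactants: 8 methyl (S)-3-{4-[2-(benzyloxy)-5-bromophenoxy]phenyl}-3-hydroxypropanoate
Product: 9 methyl (S)-3-{4-[2-(benzyloxy)-5-bromophenoxy]phenyl}-3-(trimethylsilyloxy)propanoate
Conditions: TMSCl, imidazole, CH2Cl2, 0 °C
Reagents that add atoms: chlorotrimethylsilane, C[Si](C)(C)Cl
Why: Standard imidazole-mediated silylation of a secondary alcohol removes the only O–H proton of the annulation partner and leaves the stereocentre untouched.

**Step 7**
Reactants: 10 phloroglucinol
Product: 11 3,5-bis(benzyloxy)phenol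
Conditions: BnBr (2 equiv), K2CO3, DMF, rt
Reagents that add atoms: benzyl bromide, BrCc1ccccc1
Why: Williamson etherification with two equivalents of benzyl bromide is statistical, so the diether is to be separated by chromatography from the mono- and triethers, a price accepted for a one-step entry from a commodity phenol.

**Step 8**
Reactants: 11 3,5-bis(benzyloxy)phenol
Product: 12 3,5-bis(benzyloxy)-2-bromophenol
Conditions: NBS (1.0 equiv), CH2Cl2, −78 °C to 0 °C
Reagents that add atoms: N-bromosuccinimide, O=C1CCC(=O)N1Br
Why: Electrophilic aromatic bromination at low temperature should go ortho to the free hydroxyl (two equivalent sites, each para to a benzyloxy group) rather than to the more crowded carbon between the two benzyloxy groups.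

**Step 9**
Reactants: 12 3,5-bis(benzyloxy)-2-bromophenol
Product: 15 3,5-bis(benzyloxy)-2-(trimethylsilyl)phenyl triflate, via bromoaryl silyl ether 13 (not isolated), via lithium silylphenoxide 14 (not isolated)
Conditions: HMDS, THF, 70 °C, evaporate; n-BuLi, THF, −78 °C; Tf2O, −78 °C to rt
Reagents that add atoms: hexamethyldisilazane, C[Si](C)(C)N[Si](C)(C)C; triflic anhydride, O=S(=O)(OS(=O)(=O)C(F)(F)F)C(F)(F)F
Why: O-silylation, bromine–lithium exchange (faster at −78 °C than benzylic deprotonation), retro-Brook O-to-C silyl shift driven by formation of the lithium phenoxide and trapping with Tf2O make up the standard entry to ortho-silylaryl triflates.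

**Step 10**
Reactants: 9 methyl (S)-3-{4-[2-(benzyloxy)-5-bromophenoxy]phenyl}-3-(trimethylsilyloxy)propanoate; 15 3,5-bis(benzyloxy)-2-(trimethylsilyl)phenyl triflate
Product: 18 (S)-5,7-bis(benzyloxy)-2-{4-[2-(benzyloxy)-5-bromophenoxy]phenyl}chroman-4-one, via 3,5-bis(benzyloxy)benzyne 16 (not isolated), via aryl caesium adduct 17 (not isolated)
Conditions: CsF, 18-crown-6, THF, 0 °C to rt; 15 (1.5 equiv) added slowly
Reagents that add atoms: none
Why: Proposed new method: fluoride attacks the C-silyl group of 15 and triflate departs to give aryne 16, while the same fluoride reversibly frees the caesium alkoxide of 9 in a medium that holds no O–H proton; the alkoxide oxygen adds to the aryne carbon remote from the benzyloxy group (future C8a), and the aryl anion 17 thus placed at C4a attacks the ester carbonyl and expels methoxide, which Me3SiF captures as MeOSiMe3 so that no strong base builds up. The closest known reaction types are the fluoride-triggered annulation of arynes with methyl salicylates to xanthones and the insertion of arynes into the N–C(O) bond of NH β-lactams to 2,3-dihydroquinolin-4-ones; new here is a secondary aliphatic alkoxide that carries a saturated ester. Ring F closes in the 6-exo-trig mode (C4a onto C4) after the intermolecular O1–C8a bond has tied the chain to ring D. No stereocentre is created and no bond to the carbinol carbon is made or broken, so the S configuration from step 5 becomes C2 with the same descriptor (O > aryl > CH2 > H before and after). The step needs regioselective addition to an unsymmetrical aryne, which the benzyloxy group next to the triple bond (future C5–O) secures by its inductive pull and by distorting the aryne, so that the distal carbon is the electrophilic one and the charge develops beside oxygen. It also needs acylation to outrun protonation of 17 and the flavanone to escape enolisation and ring opening, which the silyl ether, THF in place of acetonitrile, slow addition of 15 and a temperature at or below ambient are meant to secure.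

**Step 11**
Reactants: 18 (S)-5,7-bis(benzyloxy)-2-{4-[2-(benzyloxy)-5-bromophenoxy]phenyl}chroman-4-one
Product: 19 (S)-5,7-bis(benzyloxy)-2-{4-[2-(benzyloxy)-5-(4,4,5,5-tetramethyl-1,3,2-dioxaborolan-2-yl)phenoxy]phenyl}chroman-4-one
Conditions: B2pin2, PdCl2(dppf) (5 mol %), KOAc, 1,4-dioxane, 80 °C
Reagents that add atoms: bis(pinacolato)diboron, CC1(C)OB(OC1(C)C)B1OC(C)(C)C(C)(C)O1
Why: Miyaura borylation (oxidative addition of zerovalent palladium into the only C–Br bond, acetate-assisted transmetalation with B2pin2, reductive elimination) uses a base that should be too weak to enolise the flavanone appreciably in dioxane.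

**Step 12**
Reactants: 19 pinacol boronate of step 11
Product: 20 {4-(benzyloxy)-3-[4-((S)-5,7-bis(benzyloxy)-4-oxochroman-2-yl)phenoxy]phenyl}boronic acid
Conditions: NaIO4, NH4OAc, acetone–H2O, rt
Reagents that add atoms: water, O
Why: Periodate cleavage of the liberated pinacol pulls the boronate hydrolysis equilibrium to the free boronic acid under near-neutral buffered conditions that should not touch ketone, benzyl ethers or C2.

**Step 13**
Reactants: 21 2,4,6-trihydroxyacetophenone
Product: 22 2,6-dihydroxy-4-methoxyacetophenone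
Conditions: Me2SO4 (1.0 equiv), K2CO3, acetone, reflux
Reagents that add atoms: dimethyl sulfate, COS(=O)(=O)OC
Why: Williamson-type O-methylation with one equivalent should select the 4-hydroxyl, the only one that cannot hydrogen-bond to the acetyl carbonyl and hence the most acidic and nucleophilic.

**Step 14**
Reactants: 22 2,6-dihydroxy-4-methoxyacetophenone
Product: 23 2-(benzyloxy)-6-hydroxy-4-methoxyacetophenone
Conditions: BnBr (1.0 equiv), K2CO3, acetone, reflux
Reagents that add atoms: benzyl bromide, BrCc1ccccc1
Why: Williamson etherification of one of two equivalent ortho hydroxyls should stop at the monoether, because the remaining hydroxyl is then locked in a strong hydrogen bond to the carbonyl.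

**Step 15**
Reactants: 23 2-(benzyloxy)-6-hydroxy-4-methoxyacetophenone
Product: 25 5-(benzyloxy)-7-methoxy-4H-chromen-4-one, via enaminone 24 (not isolated)
Conditions: Me2NCH(OMe)2, toluene, 100 °C, evaporate; conc. HCl, CH2Cl2, 40 °C
Reagents that add atoms: N,N-dimethylformamide dimethyl acetal, COC(OC)N(C)C
Why: Condensation of the methyl ketone with the formamide acetal gives enaminone 24, and acid then triggers conjugate addition of the chelated phenol and loss of dimethylamine (the enaminone route to chromones unsubstituted at C2 and C3).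

**Step 16**
Reactants: 20 boronic acid of step 12; 25 5-(benzyloxy)-7-methoxy-4H-chromen-4-one
Product: 26 (2S)-5-(benzyloxy)-2-{4-(benzyloxy)-3-[4-((2S)-5,7-bis(benzyloxy)-4-oxochroman-2-yl)phenoxy]phenyl}-7-methoxychroman-4-one
Conditions: Pd(OCOCF3)2 (10 mol %), (R)-t-BuPyOx (12 mol %), NH4PF6 (30 mol %), H2O (5 equiv), ClCH2CH2Cl, 60 °C; 25 in excess
Reagents that add atoms: none
Why: Asymmetric conjugate addition of an arylboronic acid to a chromone under cationic divalent palladium and a pyridinooxazoline ligand (transmetalation, enantiodetermining carbopalladation of C2=C3, protonolysis of the palladium enolate) should set C2 of unit 1 as S through the tert-butyl group of the (R)-ligand, independently of the remote stereocentre and without base, so that unit 2 is left alone.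

**Step 17**
Reactants: 26 tetrabenzyl ether of step 16
Product: 27 7-O-methyltetrahydroochnaflavone, (2S,2''S)
Conditions: H2 (1 atm), Pd/C (10 wt % Pd), EtOAc–MeOH, rt
Reagents that add atoms: none
Why: Catalytic hydrogenolysis of the four benzyl aryl ethers under neutral conditions is standard for flavanones, whose hydrogen-bonded aryl ketones and cyclic C2–O1 bonds react far more slowly, and the absence of base keeps both C2 centres, including the one para to the new 4'-hydroxyl, from epimerising.

**Compound list**

1 | 5-bromosalicylaldehyde | O=Cc1cc(Br)ccc1O | starting material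
2 | 2-(benzyloxy)-5-bromobenzaldehyde | O=Cc1cc(Br)ccc1OCc1ccccc1 | intermediate
3 | 2-(benzyloxy)-5-bromophenyl formate | O=COc1cc(Br)ccc1OCc1ccccc1 | intermediate
4 | 2-(benzyloxy)-5-bromophenol | Oc1cc(Br)ccc1OCc1ccccc1 | intermediate
5 | 4'-fluoroacetophenone | CC(=O)c1ccc(F)cc1 | starting material
6 | 1-{4-[2-(benzyloxy)-5-bromophenoxy]phenyl}ethanone | CC(=O)c1ccc(Oc2cc(Br)ccc2OCc2ccccc2)cc1 | intermediate
7 | methyl 3-{4-[2-(benzyloxy)-5-bromophenoxy]phenyl}-3-oxopropanoate | COC(=O)CC(=O)c1ccc(Oc2cc(Br)ccc2OCc2ccccc2)cc1 | intermediate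
8 | methyl (S)-3-{4-[2-(benzyloxy)-5-bromophenoxy]phenyl}-3-hydroxypropanoate | O[C@H](c1ccc(Oc2cc(Br)ccc2OCc2ccccc2)cc1)CC(=O)OC | intermediate
9 | methyl (S)-3-{4-[2-(benzyloxy)-5-bromophenoxy]phenyl}-3-(trimethylsilyloxy)propanoate | C[Si](C)(C)O[C@H](c1ccc(Oc2cc(Br)ccc2OCc2ccccc2)cc1)CC(=O)OC | intermediate
10 | phloroglucinol | Oc1cc(O)cc(O)c1 | starting material
11 | 3,5-bis(benzyloxy)phenol | Oc1cc(OCc2ccccc2)cc(OCc2ccccc2)c1 | intermediate
12 | 3,5-bis(benzyloxy)-2-bromophenol | Oc1cc(OCc2ccccc2)cc(OCc2ccccc2)c1Br | intermediate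
13 | [3,5-bis(benzyloxy)-2-bromophenoxy]trimethylsilane | C[Si](C)(C)Oc1cc(OCc2ccccc2)cc(OCc2ccccc2)c1Br | intermediate
14 | lithium 3,5-bis(benzyloxy)-2-(trimethylsilyl)phenoxide | [Li+].[O-]c1cc(OCc2ccccc2)cc(OCc2ccccc2)c1[Si](C)(C)C | intermediate
15 | 3,5-bis(benzyloxy)-2-(trimethylsilyl)phenyl triflate | C[Si](C)(C)c1c(OCc2ccccc2)cc(OCc2ccccc2)cc1OS(=O)(=O)C(F)(F)F | intermediate
16 | 3,5-bis(benzyloxy)benzyne | C1#CC(OCc2ccccc2)=CC(OCc2ccccc2)=C1 | intermediate
17 | aryl caesium adduct: methyl (S)-3-[3,5-bis(benzyloxy)-2-caesiophenoxy]-3-{4-[2-(benzyloxy)-5-bromophenoxy]phenyl}propanoate | COC(=O)C[C@@H](c1ccc(Oc2cc(Br)ccc2OCc2ccccc2)cc1)Oc1cc(OCc2ccccc2)cc(OCc2ccccc2)c1[Cs] | intermediate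
18 | (S)-5,7-bis(benzyloxy)-2-{4-[2-(benzyloxy)-5-bromophenoxy]phenyl}chroman-4-one | O=C1C[C@@H](c2ccc(Oc3cc(Br)ccc3OCc3ccccc3)cc2)Oc2cc(OCc3ccccc3)cc(OCc3ccccc3)c21 | intermediate
19 | (S)-5,7-bis(benzyloxy)-2-{4-[2-(benzyloxy)-5-(4,4,5,5-tetramethyl-1,3,2-dioxaborolan-2-yl)phenoxy]phenyl}chroman-4-one | O=C1C[C@@H](c2ccc(Oc3cc(B4OC(C)(C)C(C)(C)O4)ccc3OCc3ccccc3)cc2)Oc2cc(OCc3ccccc3)cc(OCc3ccccc3)c21 | intermediate
20 | {4-(benzyloxy)-3-[4-((S)-5,7-bis(benzyloxy)-4-oxochroman-2-yl)phenoxy]phenyl}boronic acid | O=C1C[C@@H](c2ccc(Oc3cc(B(O)O)ccc3OCc3ccccc3)cc2)Oc2cc(OCc3ccccc3)cc(OCc3ccccc3)c21 | intermediate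
21 | 2,4,6-trihydroxyacetophenone | CC(=O)c1c(O)cc(O)cc1O | starting material
22 | 2,6-dihydroxy-4-methoxyacetophenone | CC(=O)c1c(O)cc(OC)cc1O | intermediate
23 | 2-(benzyloxy)-6-hydroxy-4-methoxyacetophenone | CC(=O)c1c(O)cc(OC)cc1OCc1ccccc1 | intermediate
24 | (E)-1-[2-(benzyloxy)-6-hydroxy-4-methoxyphenyl]-3-(dimethylamino)prop-2-en-1-one | CN(C)/C=C/C(=O)c1c(O)cc(OC)cc1OCc1ccccc1 | intermediate
25 | 5-(benzyloxy)-7-methoxy-4H-chromen-4-one | COc1cc(OCc2ccccc2)c2c(c1)OC=CC2=O | intermediate
26 | (2S)-5-(benzyloxy)-2-{4-(benzyloxy)-3-[4-((2S)-5,7-bis(benzyloxy)-4-oxochroman-2-yl)phenoxy]phenyl}-7-methoxychroman-4-one | COc1cc(OCc3ccccc3)c2c(c1)O[C@H](c1ccc(OCc3ccccc3)c(Oc3ccc([C@@H]4CC(=O)c5c(OCc6ccccc6)cc(OCc6ccccc6)cc5O4)cc3)c1)CC2=O | intermediate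
27 | 7-O-methyltetrahydroochnaflavone, (2S,2''S) | COc1cc(O)c2c(c1)O[C@H](c1ccc(O)c(Oc3ccc([C@@H]4CC(=O)c5c(O)cc(O)cc5O4)cc3)c1)CC2=O | target

**Step count**

Total step count: 17.
Longest linear sequence: 11 steps (1–6, 10–12, 16, 17).

**Steps most likely to fail**

**Step 10 (proposed new method).** Three things may go wrong.
- The aryl anion may be protonated before it reaches the ester, either by adventitious water or by internal transfer of a C3 proton. The ester enolate so formed would then eliminate aryloxide.
- Retro-aldol cleavage of the alkoxide may occur.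
- Base-induced opening and reclosure of ring F may erode the configuration.

The fallback uses known reactions only and makes the two bonds one after the other. It sets out from β-keto ester 7 and phenol 11 and comes back to the route at flavanone 18. Ketone 7 is hydrogenated with the antipodal catalyst RuCl2[(S)-BINAP] to the (R)-hydroxy ester F1. Phenol 11 is iodinated ortho to the hydroxyl with N-iodosuccinimide to 3,5-bis(benzyloxy)-2-iodophenol F2. A Mitsunobu etherification (DIAD, PPh3, toluene, 0 °C) joins the two with inversion to the (S)-β-aryloxy ester F3, so that O1–C2 is formed in place of O1–C8a. Iodine–magnesium exchange with i-PrMgCl·LiCl in THF at −40 °C should be much faster at the doubly oxygen-flanked iodide than at the ring B bromide. It gives the arylmagnesium chloride F4, which closes ring F on the ester in a Parham-type cyclisation and delivers 18.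

**Step 16.** Carbopalladation of a chromone that carries two donor oxygens may be slow, so that protodeboronation of the valuable boronic acid outruns addition. Facial selectivity on this acceptor is also unproven. The fallback forms O1–C2 of unit 1 last instead of C2–C1'. It sets out from bromide 18 and acetophenone 23 and comes back at tetrabenzyl ether 26.
- Bromide 18 undergoes reductive carbonylation (CO/H2, Pd(OAc)2, di(1-adamantyl)-n-butylphosphine, TMEDA, toluene, 100 °C) to the ring B aldehyde F5.
- Acetophenone 23 is converted with Boc2O and DMAP into the aryl tert-butyl carbonate F6.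
- LiHMDS rearranges F6 in a Baker–Venkataraman-type O-to-C transfer to the tert-butyl β-keto ester F7.
- Knoevenagel condensation of F5 with F7 (piperidine, AcOH, toluene, molecular sieves) gives the alkylidene β-keto ester F8.
- A cinchona-alkaloid thiourea (the pseudoenantiomer that gives 2S) catalyses the asymmetric intramolecular oxa-Michael addition in toluene at −25 °C to the flavanone-3-carboxylate F9.
- Heating F9 with TsOH in toluene at 80 °C removes isobutene and CO2 and gives 26.

**Step 11.** Acetate at 80 °C may enolise the flavanone and allow reversible retro-oxa-Michael opening of ring F, with erosion of C2. Protodeborylation of the electron-rich ring B is a second drain. The fallback moves the borylation ahead of ring closure. It sets out from hydroxy ester 8 and comes back at boronate 19. Hydroxy ester 8 has no ketone β to an aryloxy leaving group. It is borylated under the same Miyaura conditions to the boronate hydroxy ester F10 and silylated with TMSCl and imidazole to the boronate silyl ether F11. F11 is annulated with 15 under the conditions of step 10, with extra CsF to cover reversible binding of fluoride at boron. The reaction passes through aryne 16 and the boronate aryl caesium adduct F12 and gives 19 directly after aqueous work-up.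

**Further compounds**

F1 | step 10 | methyl (R)-3-{4-[2-(benzyloxy)-5-bromophenoxy]phenyl}-3-hydroxypropanoate | O[C@@H](c1ccc(Oc2cc(Br)ccc2OCc2ccccc2)cc1)CC(=O)OC
F2 | step 10 | 3,5-bis(benzyloxy)-2-iodophenol | Oc1cc(OCc2ccccc2)cc(OCc2ccccc2)c1I
F3 | step 10 | methyl (S)-3-[3,5-bis(benzyloxy)-2-iodophenoxy]-3-{4-[2-(benzyloxy)-5-bromophenoxy]phenyl}propanoate | COC(=O)C[C@@H](c1ccc(Oc2cc(Br)ccc2OCc2ccccc2)cc1)Oc1cc(OCc2ccccc2)cc(OCc2ccccc2)c1I
F4 | step 10 | arylmagnesium chloride derived from F3 | COC(=O)C[C@@H](c1ccc(Oc2cc(Br)ccc2OCc2ccccc2)cc1)Oc1cc(OCc2ccccc2)cc(OCc2ccccc2)c1[Mg]Cl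
F5 | step 16 | 4-(benzyloxy)-3-[4-((S)-5,7-bis(benzyloxy)-4-oxochroman-2-yl)phenoxy]benzaldehyde | O=C1C[C@@H](c2ccc(Oc3cc(C=O)ccc3OCc3ccccc3)cc2)Oc2cc(OCc3ccccc3)cc(OCc3ccccc3)c21
F6 | step 16 | 2-acetyl-3-(benzyloxy)-5-methoxyphenyl tert-butyl carbonate | CC(=O)c1c(OC(=O)OC(C)(C)C)cc(OC)cc1OCc1ccccc1
F7 | step 16 | tert-butyl 3-[2-(benzyloxy)-6-hydroxy-4-methoxyphenyl]-3-oxopropanoate | CC(C)(C)OC(=O)CC(=O)c1c(O)cc(OC)cc1OCc1ccccc1
F8 | step 16 | tert-butyl 2-[2-(benzyloxy)-6-hydroxy-4-methoxybenzoyl]-3-{4-(benzyloxy)-3-[4-((S)-5,7-bis(benzyloxy)-4-oxochroman-2-yl)phenoxy]phenyl}acrylate (alkene geometry not defined) | CC(C)(C)OC(=O)C(=Cc1ccc(OCc2ccccc2)c(Oc2ccc([C@@H]3CC(=O)c4c(OCc5ccccc5)cc(OCc5ccccc5)cc4O3)cc2)c1)C(=O)c1c(O)cc(OC)cc1OCc1ccccc1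
F9 | step 16 | tert-butyl (2S)-5-(benzyloxy)-2-{4-(benzyloxy)-3-[4-((2S)-5,7-bis(benzyloxy)-4-oxochroman-2-yl)phenoxy]phenyl}-7-methoxy-4-oxochroman-3-carboxylate (C3 labile, not defined) | COc1cc(OCc3ccccc3)c2c(c1)O[C@H](c1ccc(OCc3ccccc3)c(Oc3ccc([C@@H]4CC(=O)c5c(OCc6ccccc6)cc(OCc6ccccc6)cc5O4)cc3)c1)C(C(=O)OC(C)(C)C)C2=O
F10 | step 11 | methyl (S)-3-{4-[2-(benzyloxy)-5-(4,4,5,5-tetramethyl-1,3,2-dioxaborolan-2-yl)phenoxy]phenyl}-3-hydroxypropanoate | O[C@H](c1ccc(Oc2cc(B3OC(C)(C)C(C)(C)O3)ccc2OCc2ccccc2)cc1)CC(=O)OC
F11 | step 11 | methyl (S)-3-{4-[2-(benzyloxy)-5-(4,4,5,5-tetramethyl-1,3,2-dioxaborolan-2-yl)phenoxy]phenyl}-3-(trimethylsilyloxy)propanoate | C[Si](C)(C)O[C@H](c1ccc(Oc2cc(B3OC(C)(C)C(C)(C)O3)ccc2OCc2ccccc2)cc1)CC(=O)OC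
F12 | step 11 | aryl caesium adduct of F11 and aryne 16 | COC(=O)C[C@@H](c1ccc(Oc2cc(B3OC(C)(C)C(C)(C)O3)ccc2OCc2ccccc2)cc1)Oc1cc(OCc2ccccc2)cc(OCc2ccccc2)c1[Cs]
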